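## Analysis of the target

The target is a sesquiterpene diester in which one cyclobutane carries two bridges on opposite faces. Carvone locants are used throughout: C1–C6 are the enone ring (C4 the ketone, C2=C3 the alkene, C7 the methyl on C2, C1 and C5 the bridgeheads, C6 the cyclobutane CH), C8 is the quaternary C–Me carbon (methyl C10), C9 the carbinol carbon on C8, C11 the CMe2 carbon on C6, C12 the second carbinol carbon and C13 the CH2 between C12 and C9. C1 and C5 are spanned by C2=C3–C4(=O), a verbenone-type bicyclo[3.1.1]hept-3-en-2-one; C6 and C8 are spanned by C11–C12–C13–C9, a seven-membered ring. There are six stereocentres. The four cyclobutane carbons are locked to one another by the two bridges (C10 syn to the enone bridge, C9 and C11 anti to it). The two carbinols C9 (senecioate) and C12 (isovalerate) are trans across the seven-membered ring, with the C9 oxygen on the C5 side and anti to C1. Sensitive features are the pinene-type cyclobutane (acid, cations), the enone with its vinylogously acidic C7 methyl, and the conjugated senecioate. The hard points are the two fully substituted carbons C8 and C11 on the small ring, the ring closure across a 1,3-disubstituted cyclobutane, and telling apart two hindered secondary oxygens. The strategy rests on the fact that C1–C6 with C7, and C8 with C9 and C10, are the ring, ring methyl and isopropenyl group of (R)-carvone, which lacks only the C8–C1 bond. Because C1 is the carvone carbonyl carbon and C4 its allylic methylene, oxygen must later be removed from C1 and introduced at C4.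

## Retrosynthetic reasoning

**23 to 22 (C4=O).** The enone oxygen is introduced last by allylic oxidation of the C4 methylene, the pinene-to-verbenone transformation. Placing it last keeps the acidic C7 methyl of the enone out of all enolate and radical steps.

**22 to 21 and 20 (C1–H).** The bridgehead hydrogen is traced to a C1–O bond, which is the carvone carbonyl oxygen. A bridgehead of a cyclobutane allows neither ionization nor elimination, so the oxygen can only leave through a bridgehead radical from the oxalate 21. The removal is placed late because the C1 oxygen is the only element that distinguishes the C1 side from the C5 side when C9 is set.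

**20 and 19 to 18 to 17 (ester C–O bonds and C12–H).** The isovalerate is a plain acylation of 18. The senecioate and the C12 hydrogen are traced together to the β-hydroxy ketone 17. A Tishchenko-type hydride transfer from a hemiacetal on the C9 oxygen gives the trans diol and leaves the acyl group on C9, so the two oxygens are differentiated by mechanism.

**17 to 16 (C13–C9).** The seven-membered ring is opened at the aldol bond. C13 is the only enolizable position of the methyl ketone and C9 is a non-enolizable aldehyde, so the polarity is unambiguous. The silyl ether on C1 must steer the aldehyde oxygen to the C5 side.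

**16 to 15, 14 and 13 (oxidation levels).** The aldehyde comes from the C9 alcohol and the methyl ketone from a dioxolane. The C1 hydroxyl is silylated first, because a free C1–OH beside a C9 aldehyde is a β-hydroxy aldehyde on a cyclobutane and would open by retro-aldol.

**13 to 12 (C8–C1, key).** The cyclobutane is opened at the bond between the quaternary carbon and the carbonyl carbon. Forward, a titanocene reagent of trivalent titanium opens the epoxide of 12 to the tertiary C8 radical, which closes 4-exo onto the ketone. This one bond gives the cyclobutane and leaves the C2=C3 alkene for the later oxidation at C4.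

**12 to 11, 10 and 9 (side-chain masking).** The epoxide comes from the isopropenyl group. The C12 carbonyl is installed by Wacker oxidation and masked before the radical step, because a vinyl or acetyl group on C11 would sit five atoms from the C8 radical and would capture it by 5-exo closure.

**9 to 8 to 3 and 6; 3 to 1; 6 to 4 and 5 (C6–C11).** The quaternary C11 is attached to C6 by a [2,3]-sigmatropic shift of a sulfonium ylide made from the diazoketone 3 and the sulfide 6. The C6–H bond is formed last, by protonation of the enolate released on C–S cleavage. This order gives the side chain cis to the isopropenyl group, which the target requires because C11 and C9 must lie on the same face of the cyclobutane.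

## Alternatives that were turned down

**Alternative 1: ring contraction.** The cyclobutane bond C5–C6 is made by contracting a five-membered ketone. Photolysis of the diazoketone A1 in an alcohol makes C6 migrate to the carbene carbon, and the ketene is trapped as the ester A2. In A2 the seven-membered ring, both protected carbinols, C11 and C8 are already in place.
- For: ring contraction is a dependable entry to a strained four-membered ring. The C8 configuration is fixed by the ring, and no bridgehead oxygen has to be removed. On both points it is stronger than the chosen route.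
- Against: A1 has five stereocentres and no chiral-pool parent. The new C5 centre is set by protonation and must come out cis to the acetyl arm. The enone ring must still be closed afterwards by a strained condensation across the cyclobutane.
- Comparison: the chosen route takes cyclobutane and enone ring from carvone with one C–C bond and pays for it in steps 15–18.

**Alternative 2: aldol with reversed polarity and in-flask Tishchenko reduction.** The C12–C13 bond is cut the other way round: a methyl ketone on C8 and an aldehyde on C11, as in A3. The lithium enolate closes the ring, and the aldolate takes up the saturated aldehyde that carries the isovaleryl carbons and passes its hydride to the C9 ketone, giving A4.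
- For: ring closure, trans diol and first ester arise in one flask, and the hydride donor is a saturated aldehyde. On step economy of the endgame it is stronger than steps 12–14.
- Against: it does not make the cyclobutane; A3 already holds all four ring stereocentres. The new carbinol C12 forms next to CMe2, far from anything that distinguishes the C1 side from the C5 side. An enolizable aldehyde beside a lithium aldolate invites proton transfer and self-condensation.
- Comparison: the chosen route uses the same hydride-transfer logic in the opposite polarity, where the aldol carbinol C9 sits next to the C1 oxygen that directs it.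

**Alternative 3: pinacol-type ring expansion.** The C6–C11 bond is made by a 1,2-shift. In the diol A5 the carbocycle is six-membered. Ionization of the exocyclic tertiary hydroxyl makes C6 migrate from C12 to C11 and gives the ring-expanded ketone A6.
- For: a six-membered ring is easier to close than a seven-membered one. The crowded C6–C11 bond forms intramolecularly, and the C8 configuration is fixed by the ring, which is stronger than the chosen route.
- Against: a cation one bond from a pinene-type cyclobutane invites skeletal shifts and ring opening. Migration of C13 or elimination competes. A5 is a more strained cage than the target, and its own cyclobutane synthesis is open. The enone is exposed to acid.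
- Comparison: the chosen route makes the C6–C11 bond on the monocyclic ketone under neutral conditions and never generates a cation beside the four-membered ring.

Key step: step 8

## Route

Remark: carvone locants as defined in the analysis are used in all names; 8 and 12 are used as epimer mixtures (at C6 and at C8), because both centres become planar in the following step.

Step 1
Reactants: 1 (R)-(−)-carvone
Product: 3 6-diazocarvone (6-diazo-2-methyl-5-(prop-1-en-2-yl)cyclohex-2-en-1-one; C5 as in 1), via 6-(trifluoroacetyl)carvone 2 (not isolated)
Conditions: LiN(SiMe3)2, THF, −78 °C; CF3CO2CH2CF3; then MeSO2N3, Et3N, H2O, MeCN, rt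
Reagents that add atoms: methanesulfonyl azide, CS(=O)(=O)N=[N+]=[N-] (the two diazo nitrogens); 2,2,2-trifluoroethyl trifluoroacetate, FC(F)(F)COC(=O)C(F)(F)F (the trifluoroacetyl group of 2, lost again)
Why: Regitz diazo transfer in its detrifluoroacetylative form: the kinetic α′-enolate is acylated at C6 and the activated diketone hands its acyl group to the azide, leaving the diazo group at C6; C5 is not touched.

Step 2
Reactants: 4 1-bromo-3-methylbut-2-ene; 5 benzenethiol
Product: 6 (3-methylbut-2-en-1-yl)(phenyl)sulfane (prenyl phenyl sulfide)
Conditions: K2CO3, acetone, rt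
Reagents that add atoms: none
Why: SN2 displacement of a primary allylic bromide by thiolate (Williamson-type thioether synthesis).

Step 3
Reactants: 3 6-diazocarvone; 6 prenyl phenyl sulfide
Product: 8 2-methyl-6-(2-methylbut-3-en-2-yl)-6-(phenylsulfanyl)-5-(prop-1-en-2-yl)cyclohex-2-en-1-one (C5 as in 1; both C6 epimers), via sulfonium ylide 7 (not isolated)
Conditions: Rh2(OAc)4 (1 mol%), 6 (3 equiv), CH2Cl2, 40 °C, slow addition of 3
Reagents that add atoms: none
Why: Doyle–Kirmse reaction: the rhodium carbenoid at C6 is captured by sulfur, and the allyl sulfonium ylide undergoes a [2,3]-sigmatropic shift that joins C6 to the dimethyl-substituted allyl terminus, giving the C6–C11 bond with C11 quaternary and a vinyl group. The C6 configuration formed here does not matter because C6 becomes planar in step 4.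

Step 4
Reactants: 8 sulfanyl ketone
Product: 9 (5R,6S)-2-methyl-6-(2-methylbut-3-en-2-yl)-5-(prop-1-en-2-yl)cyclohex-2-en-1-one (C6 side chain cis to the isopropenyl group)
Conditions: SmI2 (2.5 equiv), THF/MeOH, −78 °C
Reagents that add atoms: none
Why: Reductive cleavage of the α-sulfanyl ketone gives the C1–C6 enolate regiospecifically; in it the isopropenyl group is pseudoaxial to avoid the in-plane C11 group. Kinetic protonation anti to it places H trans and C11 cis to the isopropenyl group, the relation the target needs.

Step 5
Reactants: 9 cis vinyl ketone
Product: 10 (5R,6S)-2-methyl-6-(2-methyl-3-oxobutan-2-yl)-5-(prop-1-en-2-yl)cyclohex-2-en-1-one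
Conditions: PdCl2 (10 mol%), CuCl (30 mol%), O2 (1 atm), DMF/H2O, rt
Reagents that add atoms: water, O (its oxygen becomes the ketone oxygen; O2 is the terminal oxidant)
Why: Wacker–Tsuji oxidation: divalent palladium oxidizes the monosubstituted vinyl group in the Markovnikov sense at C12, while the 1,1-disubstituted isopropenyl group and the enone are inert. This removes the one alkene that the C8 radical of step 8 could reach by 5-exo closure.

Step 6
Reactants: 10 cis diketone
Product: 11 (5R,6S)-2-methyl-6-[2-(2-methyl-1,3-dioxolan-2-yl)propan-2-yl]-5-(prop-1-en-2-yl)cyclohex-2-en-1-one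
Conditions: Me3SiOCH2CH2OSiMe3, Me3SiOTf (5 mol%), CH2Cl2, −78 to −20 °C; pyridine quench
Reagents that add atoms: 1,2-bis(trimethylsilyloxy)ethane, C[Si](C)(C)OCCO[Si](C)(C)C
Why: Silyl-triflate-catalysed ketalization (Noyori conditions) converts the saturated ketone and leaves the less electrophilic conjugated one. The dioxolane stops C12 from acting as a radical acceptor, and the cold aprotic conditions spare the epimerizable C6 centre.

Step 7
Reactants: 11 ketal enone
Product: 12 (5R,6S)-2-methyl-6-[2-(2-methyl-1,3-dioxolan-2-yl)propan-2-yl]-5-(2-methyloxiran-2-yl)cyclohex-2-en-1-one (both epoxide epimers)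
Conditions: mCPBA (1.1 equiv), NaHCO3, CH2Cl2, 0 °C
Reagents that add atoms: 3-chloroperoxybenzoic acid, OOC(=O)c1cccc(Cl)c1
Why: Prilezhaev epoxidation of the only electron-rich alkene; the enone C=C is deactivated and the epoxide configuration is lost in step 8.

Step 8
Reactants: 12 epoxy ketone
Product: 13 bicyclo[3.1.1]hept-2-ene diol: C1 bridgehead hydroxyl; C8 with methyl C10 syn and hydroxymethyl C9 anti to the alkene bridge; C6 with the 2-(2-methyl-1,3-dioxolan-2-yl)propan-2-yl group anti to the alkene bridge
Conditions: Cp2TiCl2 (2.5 equiv), Zn dust, THF, rt (gives Cp2TiCl); slow addition of 12, rt; aqueous NaH2PO4; separation from the C8 epimer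
Reagents that add atoms: none
Why: Cp2TiCl transfers one electron to the epoxide, which opens at the more substituted carbon to the tertiary C8 radical with a titanium-bound CH2O arm; the radical adds to the carbonyl carbon C1 in a 4-exo-trig closure, and a second Cp2TiCl reduces the alkoxy radical to the titanium alkoxide, which makes the otherwise reversible closure irreversible. The closest known reaction type is the titanocene-mediated reductive opening of an epoxy ketone with 4-exo radical addition to the ketone, the reaction that turns 8,9-epoxycarvone into a pinene-type cyclobutanol. The only ring closed is the cyclobutane, through the C1–C8 bond; no other acceptor is within reach, because C12 is a dioxolane and the enone C=C cannot be reached. The cis relation from step 4 makes the reactive conformer the ground state: the bulky C6 group is equatorial, so the C5 side chain is axial and C8 lies over C1. C1 can be attacked only on the face that carries the C5 side chain, so the bridgehead carbinol follows from C5 of carvone and the C6 group ends anti to the alkene bridge. C8 is not dictated by the ring: the radical is planar, and either CH3 or the titanium-bound arm can turn towards the C6 side chain, while the target needs the arm on that side. The two groups differ little in size, and the only bias in favour is that in the needed rotamer the arm oxygen lies synclinal to the carbonyl oxygen, so both C8 epimers are to be expected and only 13 is carried on.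

Step 9
Reactants: 13 diol
Product: 14 bis(triethylsilyl) ether of 13 (C1–OSiEt3 and C9–OSiEt3)
Conditions: Et3SiOTf (2.6 equiv), 2,6-lutidine, CH2Cl2, −78 to −40 °C
Reagents that add atoms: triethylsilyl trifluoromethanesulfonate, CC[Si](CC)(CC)OS(=O)(=O)C(F)(F)F
Why: The silyl triflate silylates the primary and the tertiary bridgehead hydroxyl. The C1 silyl ether prevents the retro-aldol opening of the cyclobutane that a free β-hydroxy aldehyde would undergo after step 11, and it later steers the aldol.

Step 10
Reactants: 14 bis(silyl) ether
Product: 15 hydroxy ketone: C9–OH primary, C12 methyl ketone (C11 bears 3-oxobutan-2-yl carbons C12 and C13), C1–OSiEt3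
Conditions: PPTS (0.3 equiv), acetone/H2O (10:1), 45 °C
Reagents that add atoms: water, O
Why: Mild acid hydrolysis removes the dioxolane and the primary silyl ether; the hindered bridgehead silyl ether and the acid-sensitive pinene-type alkene should survive pyridinium-level acidity.

Step 11
Reactants: 15 hydroxy ketone
Product: 16 keto aldehyde: C9 aldehyde on C8, C12 methyl ketone, C1–OSiEt3
Conditions: Dess–Martin periodinane, NaHCO3, CH2Cl2, 0 °C to rt
Reagents that add atoms: none
Why: Dess–Martin oxidation of the neopentylic primary alcohol; the aldehyde has no α-hydrogen and its β-oxygen is silylated, so neither epimerization nor retro-aldol can occur.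

Step 12
Reactants: 16 keto aldehyde
Product: 17 tricyclic aldol: seven-membered ring closed by the C13–C9 bond; C9–OH on the C5 side (anti to C1); C12 ketone; C1–OSiEt3
Conditions: Bu2BOTf (1.3 equiv), iPr2NEt (1.6 equiv), CH2Cl2 (0.01 M), −78 to −20 °C; pH 7 buffer, MeOH
Reagents that add atoms: none
Why: Intramolecular boron-mediated aldol addition: only C13 can be enolized, C9 is a non-enolizable aldehyde held on the same face of the cyclobutane, and the boron aldolate neither reverts nor dehydrates. The tether forces attack anti to the C10 methyl, and the aldehyde oxygen turns away from the bulky, non-chelating C1 silyloxy group, so the C9 hydroxyl ends on the C5 side as in the target.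

Step 13
Reactants: 17 tricyclic aldol
Product: 18 C9 3-methylbut-2-enoate (senecioate) with free C12–OH trans to it; C1–OSiEt3
Conditions: 3-methylbut-2-enal (8 equiv), SmI2 (30 mol%), THF, −10 °C
Reagents that add atoms: 3-methylbut-2-enal, CC(C)=CC=O
Why: Evans–Tishchenko reaction: the C9 hydroxyl forms a samarium-bound hemiacetal with the aldehyde, whose hydrogen is delivered intramolecularly to the C12 ketone on the face of the C9 oxygen. This gives the 1,3-anti (trans) diol with the senecioyl group on C9 and the C12 hydroxyl free.

Step 14
Reactants: 18 senecioate alcohol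
Product: 19 C9 senecioate, C12 3-methylbutanoate (isovalerate), C1–OSiEt3
Conditions: 3-methylbutanoyl chloride, pyridine, DMAP (cat.), CH2Cl2, 0 to 40 °C
Reagents that add atoms: 3-methylbutanoyl chloride, CC(C)CC(Cl)=O
Why: DMAP-catalysed acylation of the only free hydroxyl; no acyl migration from C9 is expected because the two oxygens are trans across the ring.

Step 15
Reactants: 19 diester silyl ether
Product: 20 diester with free C1 bridgehead hydroxyl
Conditions: HF·pyridine, pyridine/THF, 0 °C to rt
Reagents that add atoms: none
Why: Fluoride cleavage of the silyl ether under buffered conditions that leave both esters and the alkene alone; the C1 hydroxyl is anti to the C9 ester oxygen, so it cannot take over the acyl group.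

Step 16
Reactants: 20 bridgehead alcohol
Product: 21 C1 methyl oxalate of 20
Conditions: ClCOCO2Me (3 equiv), DMAP (cat.), pyridine, CH2Cl2, 0 °C to rt
Reagents that add atoms: methyl chlorooxoacetate, COC(=O)C(Cl)=O
Why: The very electrophilic oxalyl chloride half ester acylates the tertiary hydroxyl without alkoxide formation, so the neighbouring esters are not disturbed.

Step 17
Reactants: 21 oxalate
Product: 22 4-deoxo target: C9 senecioate, C12 isovalerate, C1–H, C4 methylene
Conditions: Bu3SnH (3 equiv, slow addition), AIBN (cat.), toluene, 110 °C
Reagents that add atoms: none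
Why: Barton–McCombie-type radical deoxygenation of a tertiary methyl oxalate: the stannyl radical adds to the oxalate, C1–O homolysis gives the bridgehead radical, and tin hydride caps it. The radical is pyramidal and locked, so hydrogen takes the place of oxygen, and the adjacent alkene is orthogonal to it and stays in place.

Step 18
Reactants: 22 deoxo compound
Product: 23 CNP0335239.1
Conditions: CrO3, 3,5-dimethylpyrazole, CH2Cl2, −20 °C
Reagents that add atoms: chromium trioxide, O=[Cr](=O)=O
Why: Allylic oxidation by the hexavalent chromium–pyrazole complex converts the only allylic methylene, C4, into the ketone, as in the oxidation of α-pinene to verbenone. The bridgehead C1–H cannot give a planar allyl radical, and the senecioate alkene is electron-poor.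

## Compound list

1 | (R)-(−)-carvone, (5R)-2-methyl-5-(prop-1-en-2-yl)cyclohex-2-en-1-one | CC1=CC[C@H](CC1=O)C(C)=C | starting material
2 | 6-(trifluoroacetyl)carvone (C5 as in 1; enolized at C6) | FC(F)(F)C(=O)C1[C@@H](CC=C(C)C1=O)C(C)=C | intermediate
3 | 6-diazocarvone, 6-diazo-2-methyl-5-(prop-1-en-2-yl)cyclohex-2-en-1-one (C5 as in 1) | [N-]=[N+]=C1[C@@H](CC=C(C)C1=O)C(C)=C | intermediate
4 | 1-bromo-3-methylbut-2-ene | CC(C)=CCBr | starting material
5 | benzenethiol | Sc1ccccc1 | starting material
6 | (3-methylbut-2-en-1-yl)(phenyl)sulfane | CC(C)=CCSc1ccccc1 | intermediate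
7 | sulfonium ylide: C6 carbanion of the carvone skeleton bound to phenyl(3-methylbut-2-enyl)sulfonium | CC(C)=CC[S+](c1ccccc1)[C-]2[C@@H](CC=C(C)C2=O)C(C)=C | intermediate
8 | 2-methyl-6-(2-methylbut-3-en-2-yl)-6-(phenylsulfanyl)-5-(prop-1-en-2-yl)cyclohex-2-en-1-one (C5 as in 1; both C6 epimers) | C=CC(C)(C)C1(Sc2ccccc2)[C@@H](CC=C(C)C1=O)C(C)=C | intermediate
9 | (5R,6S)-2-methyl-6-(2-methylbut-3-en-2-yl)-5-(prop-1-en-2-yl)cyclohex-2-en-1-one (cis) | C=CC(C)(C)[C@@H]1[C@@H](CC=C(C)C1=O)C(C)=C | intermediate
10 | (5R,6S)-2-methyl-6-(2-methyl-3-oxobutan-2-yl)-5-(prop-1-en-2-yl)cyclohex-2-en-1-one (cis) | CC(=O)C(C)(C)[C@@H]1[C@@H](CC=C(C)C1=O)C(C)=C | intermediate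
11 | (5R,6S)-2-methyl-6-[2-(2-methyl-1,3-dioxolan-2-yl)propan-2-yl]-5-(prop-1-en-2-yl)cyclohex-2-en-1-one (cis) | CC1(OCCO1)C(C)(C)[C@@H]2[C@@H](CC=C(C)C2=O)C(C)=C | intermediate
12 | (5R,6S)-2-methyl-6-[2-(2-methyl-1,3-dioxolan-2-yl)propan-2-yl]-5-(2-methyloxiran-2-yl)cyclohex-2-en-1-one (cis; both epoxide epimers) | CC1(OCCO1)C(C)(C)[C@@H]2[C@@H](CC=C(C)C2=O)C3(C)CO3 | intermediate
13 | bicyclo[3.1.1]hept-2-ene diol: C1–OH; C8 with C10 methyl syn and CH2OH (C9) anti to the alkene bridge; C6 ketal side chain anti | CC1(OCCO1)C(C)(C)[C@@H]2[C@H]3CC=C(C)[C@]2(O)[C@@]3(C)CO | intermediate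
14 | bis(triethylsilyl) ether of 13 | CC1(OCCO1)C(C)(C)[C@@H]2[C@H]3CC=C(C)[C@]2(O[Si](CC)(CC)CC)[C@@]3(C)CO[Si](CC)(CC)CC | intermediate
15 | hydroxy ketone: C9–OH, C12 methyl ketone, C1–OSiEt3 | CC(=O)C(C)(C)[C@@H]1[C@H]2CC=C(C)[C@]1(O[Si](CC)(CC)CC)[C@@]2(C)CO | intermediate
16 | keto aldehyde: C9 aldehyde, C12 methyl ketone, C1–OSiEt3 | CC(=O)C(C)(C)[C@@H]1[C@H]2CC=C(C)[C@]1(O[Si](CC)(CC)CC)[C@@]2(C)C=O | intermediate
17 | tricyclic aldol: C9–OH on the C5 side, C12 ketone, C1–OSiEt3 | O[C@@H]1CC(=O)C(C)(C)[C@@H]2[C@H]3CC=C(C)[C@]2(O[Si](CC)(CC)CC)[C@]31C | intermediate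
18 | C9 senecioate, C12–OH trans to it, C1–OSiEt3 | CC(C)=CC(=O)O[C@@H]1C[C@@H](O)C(C)(C)[C@@H]2[C@H]3CC=C(C)[C@]2(O[Si](CC)(CC)CC)[C@]31C | intermediate
19 | C9 senecioate, C12 isovalerate, C1–OSiEt3 | CC(C)=CC(=O)O[C@@H]1C[C@@H](OC(=O)CC(C)C)C(C)(C)[C@@H]2[C@H]3CC=C(C)[C@]2(O[Si](CC)(CC)CC)[C@]31C | intermediate
20 | C9 senecioate, C12 isovalerate, C1–OH | CC(C)=CC(=O)O[C@@H]1C[C@@H](OC(=O)CC(C)C)C(C)(C)[C@@H]2[C@H]3CC=C(C)[C@]2(O)[C@]31C | intermediate
21 | C1 methyl oxalate of 20 | CC(C)=CC(=O)O[C@@H]1C[C@@H](OC(=O)CC(C)C)C(C)(C)[C@@H]2[C@H]3CC=C(C)[C@]2(OC(=O)C(=O)OC)[C@]31C | intermediate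
22 | 4-deoxo target (C1–H, C4 methylene) | CC(C)=CC(=O)O[C@@H]1C[C@@H](OC(=O)CC(C)C)C(C)(C)[C@@H]2[C@H]3CC=C(C)[C@@H]2[C@]31C | intermediate
23 | CNP0335239.1 | CC(C)=CC(=O)O[C@@H]1C[C@@H](OC(=O)CC(C)C)C(C)(C)[C@@H]2[C@H]3C(=O)C=C(C)[C@@H]2[C@]31C | target

## Step count and least certain steps

Total: 18 steps. Longest linear sequence: 17 steps (1 to 23 through steps 1 and 3–18).

**Step 8 (key step).** The most likely failure is poor facial selectivity at C8: the planar radical can close with either the methyl group or the titanium-bound arm turned towards the C6 side chain, and the two groups are of similar size. A second risk is premature reduction of the radical, or its capture by titanium followed by elimination to an allylic alcohol, before the slow 4-exo closure.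
Fallback, from 11 back to 14: the stereochemical question is removed by giving C8 two oxygenated arms. Ene-type chlorination of the isopropenyl methyl of 11 (Ca(OCl)2, CO2, CH2Cl2/H2O) gives the allylic chloride F1. Acetate displacement (KOAc, Bu4NI, DMF) gives the allylic acetate F2, and mCPBA gives the epoxy acetate F3. Closure with Cp2TiCl as in step 8, followed by methanolysis (K2CO3, MeOH), gives from either mode of closure the same triol F4, in which C8 is no longer a stereocentre. Only the arm syn to the alkene can reach C2, so iodoetherification (I2, NaHCO3, MeCN) ties it up as the cyclic iodo ether F5. Silylation as in step 9 gives the bis(triethylsilyl) ether F6. Zinc (Zn, NH4Cl, EtOH) restores the alkene and frees the syn hydroxymethyl group in the alcohol F7. Mesylation (MsCl, Et3N) gives the mesylate F8, and LiEt3BH reduction turns that arm into the C10 methyl group, which gives 14.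

**Step 12.** Closure of a seven-membered ring through a closed boron transition state may be slow, so that intermolecular aldol addition competes, and the selectivity for the C9 hydroxyl on the C5 side may erode if the aldehyde does not turn away from the silyloxy group.
Fallback, from 15 back to 17: Me3SiOTf and Et3N convert 15 into the silyl enol ether F9 (the primary hydroxyl is silylated as well). N-Bromosuccinimide and aqueous work-up give the bromomethyl ketone F10, and Dess–Martin oxidation gives the bromo keto aldehyde F11. SmI2 (THF, −78 °C) then closes the ring by an intramolecular samarium Reformatsky reaction, which is irreversible at low temperature, to 17.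

**Step 13.** Hydride transfer from the hemiacetal of a conjugated aldehyde may be slow, and the samarium Lewis acid may then open 17 by retro-aldol or leave the reaction incomplete.
Fallback, from 17 back to 19: the Tishchenko reaction is run with 4-nitrobenzaldehyde (SmI2 cat.), a reactive aromatic aldehyde, giving the 4-nitrobenzoate F12. Isovalerylation as in step 14 gives the mixed diester F13. The activated aryl ester is cleaved selectively (K2CO3, MeOH, 0 °C) to the C9 alcohol F14. Acylation with 3-methylbut-2-enoic acid (2,4,6-trichlorobenzoyl chloride, Et3N, DMAP) gives 19.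

**Step 17.** The bridgehead radical on a cyclobutane is strained, so fragmentation of the tin adduct may be slow and reduction may stop at the alcohol 20 or a formate.
Fallback, from 21 back to 22: CsOH (1 equiv, THF/H2O, 0 °C) hydrolyses only the activated methyl ester to the cesium oxalate F15. An excited iridium photocatalyst (Ir[dF(CF3)ppy]2(dtbbpy)PF6, blue light, DME/H2O) oxidizes F15, which loses two molecules of CO2. The bridgehead radical takes hydrogen from a thiol co-catalyst (methyl thioglycolate) and gives 22, so the radical forms irreversibly and without tin.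

**Step 4 (with steps 5 and 6).** The cis epimer is the less stable one; protonation may not be fully selective, and partial epimerization at C6 towards trans may occur under the mildly acidic conditions of steps 5 and 6.
Fallback, from 11 back to 11 (no new compound, F0): the C6 centre is reset just before epoxidation by deprotonating the epimer mixture of 11 at C6, its only α′ hydrogen, with LiN(SiMe3)2 (THF, −78 °C) and protonating the enolate with 2,6-di-tert-butyl-4-methylphenol at −78 °C, which again delivers the proton anti to the isopropenyl group.

## Further compounds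

F1 | step 8 | allylic chloride of 11 (C10 chloride) | CC1(OCCO1)C(C)(C)[C@@H]2[C@@H](CC=C(C)C2=O)C(=C)CCl
F2 | step 8 | allylic acetate of 11 (C10 acetate) | CC1(OCCO1)C(C)(C)[C@@H]2[C@@H](CC=C(C)C2=O)C(=C)COC(C)=O
F3 | step 8 | epoxy acetate (both epoxide epimers) | CC1(OCCO1)C(C)(C)[C@@H]2[C@@H](CC=C(C)C2=O)C3(COC(C)=O)CO3
F4 | step 8 | triol: C1–OH and two hydroxymethyl groups on C8 | CC1(OCCO1)C(C)(C)[C@@H]2[C@H]3CC=C(C)[C@]2(O)C3(CO)CO
F5 | step 8 | cyclic iodo ether: syn arm oxygen bonded to C2, iodine on C3; C1–OH and anti CH2OH free | CC1(OCCO1)C(C)(C)[C@@H]2[C@H]3C[C@@H](I)[C@]4(C)OC[C@@]3(CO)[C@]24O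
F6 | step 8 | bis(triethylsilyl) ether of F5 | CC1(OCCO1)C(C)(C)[C@@H]2[C@H]3C[C@@H](I)[C@]4(C)OC[C@@]3(CO[Si](CC)(CC)CC)[C@]24O[Si](CC)(CC)CC
F7 | step 8 | alcohol: alkene restored, syn CH2OH free, anti CH2OSiEt3, C1–OSiEt3 | CC1(OCCO1)C(C)(C)[C@@H]2[C@H]3CC=C(C)[C@]2(O[Si](CC)(CC)CC)[C@@]3(CO)CO[Si](CC)(CC)CC
F8 | step 8 | mesylate of F7 | CC1(OCCO1)C(C)(C)[C@@H]2[C@H]3CC=C(C)[C@]2(O[Si](CC)(CC)CC)[C@@]3(COS(C)(=O)=O)CO[Si](CC)(CC)CC
F9 | step 12 | trimethylsilyl enol ether of 15 (C9–OSiMe3) | C=C(O[Si](C)(C)C)C(C)(C)[C@@H]1[C@H]2CC=C(C)[C@]1(O[Si](CC)(CC)CC)[C@@]2(C)CO[Si](C)(C)C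
F10 | step 12 | bromomethyl ketone with free C9–OH | BrCC(=O)C(C)(C)[C@@H]1[C@H]2CC=C(C)[C@]1(O[Si](CC)(CC)CC)[C@@]2(C)CO
F11 | step 12 | bromo keto aldehyde | BrCC(=O)C(C)(C)[C@@H]1[C@H]2CC=C(C)[C@]1(O[Si](CC)(CC)CC)[C@@]2(C)C=O
F12 | step 13 | C9 4-nitrobenzoate with free C12–OH trans to it | O=C(O[C@@H]1C[C@@H](O)C(C)(C)[C@@H]2[C@H]3CC=C(C)[C@]2(O[Si](CC)(CC)CC)[C@]31C)c4ccc(cc4)[N+]([O-])=O
F13 | step 13 | C9 4-nitrobenzoate, C12 isovalerate | O=C(O[C@@H]1C[C@@H](OC(=O)CC(C)C)C(C)(C)[C@@H]2[C@H]3CC=C(C)[C@]2(O[Si](CC)(CC)CC)[C@]31C)c4ccc(cc4)[N+]([O-])=O
F14 | step 13 | C9 alcohol, C12 isovalerate, C1–OSiEt3 | O[C@@H]1C[C@@H](OC(=O)CC(C)C)C(C)(C)[C@@H]2[C@H]3CC=C(C)[C@]2(O[Si](CC)(CC)CC)[C@]31C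
F15 | step 17 | cesium oxalate of 20 | CC(C)=CC(=O)O[C@@H]1C[C@@H](OC(=O)CC(C)C)C(C)(C)[C@@H]2[C@H]3CC=C(C)[C@]2(OC(=O)C(=O)[O-])[C@]31C.[Cs+]
F0 | step 4 | none | none
A1 | alternative 1 | bicyclo[4.2.1]nonane α-diazoketone | CC(C)(C)[Si](C)(C)O[C@@H]1C[C@@H](OCc2ccc(OC)cc2)C(C)(C)[C@@H]2C(=O)C(=[N+]=[N-])[C@@]1(C)[C@H]2C3(C)OCCO3
A2 | alternative 1 | methyl bicyclo[4.1.1]octane-7-carboxylate with cis masked acetyl group | CC(C)(C)[Si](C)(C)O[C@@H]1C[C@@H](OCc2ccc(OC)cc2)C(C)(C)[C@@H]2[C@@H](C(=O)OC)[C@@]1(C)[C@H]2C3(C)OCCO3
A3 | alternative 2 | keto aldehyde: acetyl group on C8, aldehyde on C11 | O=CC(C)(C)[C@@H]1[C@H]2CC=C(C)[C@@H]1[C@]2(C(C)=O)C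
A4 | alternative 2 | tricyclic alkene with C12 isovalerate and free C9 hydroxyl | O[C@@H]1C[C@@H](OC(=O)CC(C)C)C(C)(C)[C@@H]2[C@H]3CC=C(C)[C@@H]2[C@]31C
A5 | alternative 3 | six-membered-ring vicinal diol (ring carbinol of either configuration) | CC(C)(C)[Si](C)(C)O[C@@H]1CC(O)(C(C)(C)O)[C@@H]2[C@H]3C(=O)C=C(C)[C@@H]2[C@]31C
A6 | alternative 3 | tricyclic enone with ketone at C12 and silyl ether at C9 | CC(C)(C)[Si](C)(C)O[C@@H]1CC(=O)C(C)(C)[C@@H]2[C@H]3C(=O)C=C(C)[C@@H]2[C@]31C
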